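**Retrosynthetic overview**
1. Target 10 ⇐ phenol 9: the quinone ring is made last by para-oxygenation of 2-hexaprenyl-6-methoxyphenol, the same phenol → 1,4-quinone event that closes the biosynthesis. The six ring carbons are bought as guaiacol, so this is the only ring-level step.
2. 9 ⇐ ether 8: the aryl–C1′ bond comes from an O→C [1,3] prenyl shift in hexaprenyl guaiacyl ether (ion-pair prenyl transfer ortho to the phenol oxygen), not from an aryl-metal plus prenyl halide.
3. 8 ⇐ 5 + 6: the C12′–C13′ bond comes from α,α′ allylbarium coupling of two C15 units.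
4. 5 ⇐ 3 ⇐ 1 + 2: E-selective ω-hydroxylation and bromination of farnesyl guaiacyl ether. The guaiacyl ether is the only protecting group and is never removed; it becomes the product.

Assumption: the target has no stereocentre, so "single enantiomer" is read as the single all-E isomer (five E-trisubstituted alkenes) of the SMILES. Guaiacol, (2E,6E)-farnesyl bromide and (2E,6E)-farnesyl chloride are taken as catalogue materials.

**Step 1**
Reactants: 1 guaiacol (2-methoxyphenol); 2 (2E,6E)-farnesyl bromide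
Product: 3 (2E,6E)-farnesyl 2-methoxyphenyl ether, i.e. 1-methoxy-2-{[(2E,6E)-3,7,11-trimethyldodeca-2,6,10-trien-1-yl]oxy}benzene
Conditions: K2CO3 (2 equiv), acetone, reflux, 12 h
Reagents that add atoms: none
Why: Williamson ether synthesis, in which the phenoxide attacks the primary allylic bromide at oxygen by SN2 in a polar medium, so the 2E,6E geometry is untouched and the resulting aryl ether serves both as phenol protection and as the latent prenyl donor.

**Step 2**
Reactants: 3 (2E,6E)-farnesyl 2-methoxyphenyl ether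
Product: 4 (2E,6E,10E)-12-(2-methoxyphenoxy)-2,6,10-trimethyldodeca-2,6,10-trien-1-ol
Conditions: SeO2 (0.3 equiv), t-BuOOH (70% aq, 3 equiv), salicylic acid (0.1 equiv), CH2Cl2, 0 °C → rt; stop at about 60% conversion and recycle 3
Reagents that add atoms: tert-butyl hydroperoxide, CC(C)(C)OO (terminal oxidant; the O atom is passed on through catalytic selenium dioxide, O=[Se]=O)
Why: Sharpless SeO2/t-BuOOH allylic oxidation (ene reaction then [2,3]-sigmatropic shift) attacks the most electron-rich and least hindered terminal trisubstituted alkene and oxidises only its E-methyl group, which sets the 10E geometry of the new allylic alcohol, while the 2,3-alkene is deactivated by its allylic aryloxy group.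

**Step 3**
Reactants: 4 (2E,6E,10E)-12-(2-methoxyphenoxy)-2,6,10-trimethyldodeca-2,6,10-trien-1-ol
Product: 5 1-{[(2E,6E,10E)-12-bromo-3,7,11-trimethyldodeca-2,6,10-trien-1-yl]oxy}-2-methoxybenzene
Conditions: CBr4 (1.3 equiv), PPh3 (1.3 equiv), CH2Cl2, 0 °C, 30 min
Reagents that add atoms: carbon tetrabromide, BrC(Br)(Br)Br
Why: Appel reaction, in which bromide displaces the activated oxygen at the primary carbon by SN2 under neutral conditions, so there is no allylic transposition, no E/Z loss and no cleavage of the aryl allyl ether.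

**Step 4**
Reactants: 5 1-{[(2E,6E,10E)-12-bromo-3,7,11-trimethyldodeca-2,6,10-trien-1-yl]oxy}-2-methoxybenzene; 6 (2E,6E)-farnesyl chloride
Product: 8 (2E,6E,10E,14E,18E)-hexaprenyl 2-methoxyphenyl ether, i.e. 1-{[(2E,6E,10E,14E,18E)-3,7,11,15,19,23-hexamethyltetracosa-2,6,10,14,18,22-hexaen-1-yl]oxy}-2-methoxybenzene, via farnesylbarium chloride 7 (not isolated)
Conditions: BaI2 (anhydrous), lithium biphenylide (2 equiv per Ba), THF, rt; then 6 (2 equiv relative to 5), −78 °C, 30 min; then 5, THF, −78 °C, 1 h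
Reagents that add atoms: none
Why: allylbarium α,α′-selective allyl–allyl cross-coupling, in which the barium reagent formed at −78 °C keeps its E geometry and attacks the primary allylic bromide through its α-carbon by SN2, giving the head-to-tail CH2–CH2 link of the regular chain with all five E alkenes in place (geometry from 2, 6 and step 2).

**Step 5**
Reactants: 8 (2E,6E,10E,14E,18E)-hexaprenyl 2-methoxyphenyl ether
Product: 9 2-[(2E,6E,10E,14E,18E)-3,7,11,15,19,23-hexamethyltetracosa-2,6,10,14,18,22-hexaen-1-yl]-6-methoxyphenol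
Conditions: Florisil (oven-activated, about 10 wt equiv), toluene, 100 °C; stop at full consumption of 8
Reagents that add atoms: none
Why: Florisil-promoted formal [1,3]-O→C prenyl shift, in which the surface acid ionises the aryl allyl ether to a tight hexaprenyl cation/guaiacolate ion pair that recombines at the only free ortho carbon through the unsubstituted C1′ terminus, the chemical counterpart of the aromatic prenyl-transferase step, with the 2′E alkene kept because the E-allyl cation neither rotates nor cyclises in the non-polar medium.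

**Step 6**
Reactants: 9 2-[(2E,6E,10E,14E,18E)-hexaprenyl]-6-methoxyphenol
Product: 10 2-methoxy-6-[(2E,6E,10E,14E,18E)-3,7,11,15,19,23-hexamethyltetracosa-2,6,10,14,18,22-hexaen-1-yl]-1,4-benzoquinone (target)
Conditions: Fremy's salt (2.5 equiv), aq KH2PO4, acetone/Et2O/H2O, Bu4NHSO4 (cat.), 0 °C → rt, dark
Reagents that add atoms: potassium nitrosodisulfonate (Fremy's salt), [K+].[K+].[O]N(S(=O)(=O)[O-])S(=O)(=O)[O-]
Why: Teuber oxidation, in which one nitroxyl radical removes the phenolic hydrogen and a second couples at the free para position of the 2,6-disubstituted phenoxyl radical before elimination to the 1,4-benzoquinone, the same para-oxygenation by which the quinone ring arises in nature, and the reagent leaves isolated trisubstituted alkenes alone.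

**Compound list**
1 | guaiacol (2-methoxyphenol) | COc1ccccc1O | starting material
2 | (2E,6E)-farnesyl bromide | BrC/C=C(\C)CC/C=C(\C)CCC=C(C)C | starting material
3 | (2E,6E)-farnesyl 2-methoxyphenyl ether | COc1ccccc1OC/C=C(\C)CC/C=C(\C)CCC=C(C)C | intermediate
4 | (2E,6E,10E)-12-(2-methoxyphenoxy)-2,6,10-trimethyldodeca-2,6,10-trien-1-ol | COc1ccccc1OC/C=C(\C)CC/C=C(\C)CC/C=C(\C)CO | intermediate
5 | 1-{[(2E,6E,10E)-12-bromo-3,7,11-trimethyldodeca-2,6,10-trien-1-yl]oxy}-2-methoxybenzene | COc1ccccc1OC/C=C(\C)CC/C=C(\C)CC/C=C(\C)CBr | intermediate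
6 | (2E,6E)-farnesyl chloride | ClC/C=C(\C)CC/C=C(\C)CCC=C(C)C | starting material
7 | (2E,6E)-farnesylbarium chloride | Cl[Ba]C/C=C(\C)CC/C=C(\C)CCC=C(C)C | intermediate
8 | (2E,6E,10E,14E,18E)-hexaprenyl 2-methoxyphenyl ether | COc1ccccc1OC/C=C(\C)CC/C=C(\C)CC/C=C(\C)CC/C=C(\C)CC/C=C(\C)CCC=C(C)C | intermediate
9 | 2-[(2E,6E,10E,14E,18E)-hexaprenyl]-6-methoxyphenol | COc1cccc(C/C=C(\C)CC/C=C(\C)CC/C=C(\C)CC/C=C(\C)CC/C=C(\C)CCC=C(C)C)c1O | intermediate
10 | 2-methoxy-6-[(2E,6E,10E,14E,18E)-hexaprenyl]-1,4-benzoquinone | COC1=CC(=O)C=C(C/C=C(\C)CC/C=C(\C)CC/C=C(\C)CC/C=C(\C)CC/C=C(\C)CCC=C(C)C)C1=O | target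

**Totals**
Total step count: 6. Longest linear sequence: 6 (steps 1–6; farnesyl chloride 6 enters at step 4).

**Three steps most likely to fail**

Step 5 (O→C shift). The risks are para migration to C4, acid-induced chroman formation or polyene cyclisation, and partial E/Z loss at C2′. The fallback makes the aryl–carbon bond by SN2 C-alkylation of a phenoxide at the C15 stage and extends the chain afterwards on a silyl-protected phenol. It sets out from 1 and 2 and comes back at 9. Guaiacol 1 is deprotonated with NaH in toluene to sodium 2-methoxyphenolate F1. This suspension is C-alkylated at the free ortho carbon by 2 (toluene, rt) to give 2-[(2E,6E)-farnesyl]-6-methoxyphenol F2. TBSCl/imidazole in DMF gives tert-butyl{2-[(2E,6E)-farnesyl]-6-methoxyphenoxy}dimethylsilane F3. SeO2/t-BuOOH as in step 2 gives (2E,6E,10E)-12-{2-[(tert-butyldimethylsilyl)oxy]-3-methoxyphenyl}-2,6,10-trimethyldodeca-2,6,10-trien-1-ol F4. CBr4/PPh3 gives tert-butyl{2-[(2E,6E,10E)-12-bromo-3,7,11-trimethyldodeca-2,6,10-trien-1-yl]-6-methoxyphenoxy}dimethylsilane F5. Coupling with 7 (made from 6 as in step 4) gives tert-butyl{2-[(2E,6E,10E,14E,18E)-hexaprenyl]-6-methoxyphenoxy}dimethylsilane F6, and TBAF in THF releases 9.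

Step 4 (allylbarium coupling). The risks are that active barium is technically demanding, that Wurtz homocoupling gives squalene, and that some α,γ-coupling occurs. The fallback uses a sulfone-stabilised carbanion instead of an allyl metal and removes the sulfonyl group only after the aryl shift, because Pd/hydride would also cleave the allyl aryl ether. It sets out from 5 (with 2 as the source of the nucleophile) and comes back at 9. Bromide 2 and sodium p-toluenesulfinate in DMF give (2E,6E)-farnesyl p-tolyl sulfone F7. n-BuLi in THF at −78 °C gives α-lithio farnesyl p-tolyl sulfone F8, which is not isolated. Alkylation with 5 gives 1-{[(2E,6E,10E,14E,18E)-3,7,11,15,19,23-hexamethyl-13-(p-tolylsulfonyl)tetracosa-2,6,10,14,18,22-hexaen-1-yl]oxy}-2-methoxybenzene F9, racemic at C13. Florisil in toluene as in step 5 gives 2-[(2E,6E,10E,14E,18E)-3,7,11,15,19,23-hexamethyl-13-(p-tolylsulfonyl)tetracosa-2,6,10,14,18,22-hexaen-1-yl]-6-methoxyphenol F10. PdCl2(dppp)/LiEt3BH in THF at 0 °C then delivers hydride to the less substituted allyl terminus and gives 9.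

Step 2 (SeO2 ω-oxidation). The risks are modest conversion, over-oxidation to the enal and attack at internal alkenes. The fallback cleaves the terminal alkene and rebuilds it by E-selective olefination instead of C–H oxidation. It sets out from 3 and comes back at 4. NBS in THF/H2O at 0 °C gives the terminal bromohydrin (6E,10E)-3-bromo-12-(2-methoxyphenoxy)-2,6,10-trimethyldodeca-6,10-dien-2-ol F11. K2CO3 in MeOH gives 3-[(3E,7E)-9-(2-methoxyphenoxy)-3,7-dimethylnona-3,7-dien-1-yl]-2,2-dimethyloxirane F12. HIO4·2H2O in THF/Et2O gives (4E,8E)-10-(2-methoxyphenoxy)-4,8-dimethyldeca-4,8-dienal F13. Wittig reaction with Ph3P=C(CH3)CO2Et in CH2Cl2 gives ethyl (2E,6E,10E)-12-(2-methoxyphenoxy)-2,6,10-trimethyldodeca-2,6,10-trienoate F14, and DIBAL-H in CH2Cl2 at −78 °C gives 4.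

**Further compounds**
F1 | step 5 | sodium 2-methoxyphenolate | COc1ccccc1[O-].[Na+]
F2 | step 5 | 2-[(2E,6E)-farnesyl]-6-methoxyphenol | COc1cccc(C/C=C(\C)CC/C=C(\C)CCC=C(C)C)c1O
F3 | step 5 | tert-butyl{2-[(2E,6E)-farnesyl]-6-methoxyphenoxy}dimethylsilane | COc1cccc(C/C=C(\C)CC/C=C(\C)CCC=C(C)C)c1O[Si](C)(C)C(C)(C)C
F4 | step 5 | (2E,6E,10E)-12-{2-[(tert-butyldimethylsilyl)oxy]-3-methoxyphenyl}-2,6,10-trimethyldodeca-2,6,10-trien-1-ol | COc1cccc(C/C=C(\C)CC/C=C(\C)CC/C=C(\C)CO)c1O[Si](C)(C)C(C)(C)C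
F5 | step 5 | tert-butyl{2-[(2E,6E,10E)-12-bromo-3,7,11-trimethyldodeca-2,6,10-trien-1-yl]-6-methoxyphenoxy}dimethylsilane | COc1cccc(C/C=C(\C)CC/C=C(\C)CC/C=C(\C)CBr)c1O[Si](C)(C)C(C)(C)C
F6 | step 5 | tert-butyl{2-[(2E,6E,10E,14E,18E)-hexaprenyl]-6-methoxyphenoxy}dimethylsilane | COc1cccc(C/C=C(\C)CC/C=C(\C)CC/C=C(\C)CC/C=C(\C)CC/C=C(\C)CCC=C(C)C)c1O[Si](C)(C)C(C)(C)C
F7 | step 4 | (2E,6E)-farnesyl p-tolyl sulfone | Cc1ccc(cc1)S(=O)(=O)C/C=C(\C)CC/C=C(\C)CCC=C(C)C
F8 | step 4 | α-lithio farnesyl p-tolyl sulfone | [Li]C(/C=C(\C)CC/C=C(\C)CCC=C(C)C)S(=O)(=O)c1ccc(C)cc1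
F9 | step 4 | 1-{[(2E,6E,10E,14E,18E)-3,7,11,15,19,23-hexamethyl-13-(p-tolylsulfonyl)tetracosa-2,6,10,14,18,22-hexaen-1-yl]oxy}-2-methoxybenzene (racemic at C13) | COc1ccccc1OC/C=C(\C)CC/C=C(\C)CC/C=C(\C)CC(/C=C(\C)CC/C=C(\C)CCC=C(C)C)S(=O)(=O)c1ccc(C)cc1
F10 | step 4 | 2-[(2E,6E,10E,14E,18E)-3,7,11,15,19,23-hexamethyl-13-(p-tolylsulfonyl)tetracosa-2,6,10,14,18,22-hexaen-1-yl]-6-methoxyphenol (racemic at C13) | COc1cccc(C/C=C(\C)CC/C=C(\C)CC/C=C(\C)CC(/C=C(\C)CC/C=C(\C)CCC=C(C)C)S(=O)(=O)c2ccc(C)cc2)c1O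
F11 | step 2 | (6E,10E)-3-bromo-12-(2-methoxyphenoxy)-2,6,10-trimethyldodeca-6,10-dien-2-ol (racemic) | COc1ccccc1OC/C=C(\C)CC/C=C(\C)CCC(Br)C(C)(C)O
F12 | step 2 | 3-[(3E,7E)-9-(2-methoxyphenoxy)-3,7-dimethylnona-3,7-dien-1-yl]-2,2-dimethyloxirane (racemic) | COc1ccccc1OC/C=C(\C)CC/C=C(\C)CCC1OC1(C)C
F13 | step 2 | (4E,8E)-10-(2-methoxyphenoxy)-4,8-dimethyldeca-4,8-dienal | COc1ccccc1OC/C=C(\C)CC/C=C(\C)CCC=O
F14 | step 2 | ethyl (2E,6E,10E)-12-(2-methoxyphenoxy)-2,6,10-trimethyldodeca-2,6,10-trienoate | COc1ccccc1OC/C=C(\C)CC/C=C(\C)CC/C=C(\C)C(=O)OCC
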